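**Retrosynthetic overview**

1. The last ring closure is the C1–C2 bond of the 6,8-dioxabicyclo[3.2.2]nonan-7-one. In the precursor both carbons are oxygen-bearing acceptor carbons: the acetoxy ketal carbon of a 2-oxo-acid hemiketal and an aldehyde carbon. SmI2 reverses the polarity of the ketal carbon (an α-oxy carbanion held as a trivalent samarium enolate), which adds to the aldehyde across the ring and sets C1 and C2.
2. The first ring, the 1,4-dioxan-2-one, comes from a 2-oxo acid opening a (2S,3S)-trisubstituted epoxide at its tertiary carbon with inversion (sets C5); the freed C9 hydroxyl then closes the hemiketal.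
3. The epoxide fragment comes from nerol: allylic hydroxylation, Sharpless epoxidation (absolute configuration), then triflate/acetylide (alkyne as latent aldehyde).
4. The 2-oxo-acid fragment is made by coupling a ketone homoenolate (cyclopropanol opened on palladium) with a (Z)-iodoalkene from propargyl alcohol.
5. Ring order: six-membered dioxanone first, seven-membered bridge second; desilylation last.

Assumption: the target is the drawn enantiomer, (1R,2S,5R,9S) in the locants of the 6,8-dioxabicyclo[3.2.2]nonan-7-one core (C1 quaternary, C2 carbinol, C5 methyl-bearing, C9 ether CH), with both side-chain alkenes Z.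

**Route**

Step 1
Reactants: 1 nerol [(2Z)-3,7-dimethylocta-2,6-dien-1-ol]
Product: 2 neryl silyl ether tert-butyl{[(2Z)-3,7-dimethylocta-2,6-dien-1-yl]oxy}diphenylsilane
Conditions: TBDPSCl, imidazole, DMF, 23 °C
Reagents that add atoms: tert-butyl(chloro)diphenylsilane, CC(C)(C)[Si](Cl)(c1ccccc1)c1ccccc1
Why: Imidazole-promoted silylation of the primary alcohol gives an acid-stable ether that survives to the last step; no stereocentre is involved.

Step 2
Reactants: 2 neryl silyl ether
Product: 3 allylic alcohol (2E,6Z)-8-[(tert-butyldiphenylsilyl)oxy]-2,6-dimethylocta-2,6-dien-1-ol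
Conditions: SeO2 (cat.), t-BuOOH, salicylic acid (cat.), CH2Cl2, 23 °C
Reagents that add atoms: tert-butyl hydroperoxide, CC(C)(C)OO
Why: SeO2-catalysed allylic hydroxylation (ene reaction then [2,3]-sigmatropic shift) attacks the (E)-methyl of the terminal gem-dimethyl group and gives the (E)-allylic alcohol, while the alkene next to the silyloxy group is deactivated.

Step 3
Reactants: 3 allylic alcohol
Product: 4 epoxy alcohol [(2S,3S)-3-{(3Z)-5-[(tert-butyldiphenylsilyl)oxy]-3-methylpent-3-en-1-yl}-2-methyloxiran-2-yl]methanol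
Conditions: Ti(OiPr)4 (10 mol %), L-(+)-diethyl tartrate (12 mol %), t-BuOOH, 4 Å molecular sieves, CH2Cl2, −20 °C
Reagents that add atoms: tert-butyl hydroperoxide, CC(C)(C)OO
Why: In this Katsuki–Sharpless asymmetric epoxidation only the allylic-alcohol alkene binds to titanium, and L-(+)-tartrate delivers oxygen to the face that gives the (2S,3S)-epoxide (future C9 and, after the later inversion, C5).

Step 4
Reactants: 4 epoxy alcohol
Product: 6 alkynyl epoxide tert-butyl({(2Z)-3-methyl-5-[(2S,3S)-3-methyl-3-(prop-2-yn-1-yl)oxiran-2-yl]pent-2-en-1-yl}oxy)diphenylsilane, via epoxy triflate 5 (not isolated)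
Conditions: Tf2O, 2,6-lutidine, CH2Cl2, −78 °C; then LiC≡CH (from acetylene and n-BuLi), THF–DMPU, −78 → −20 °C
Reagents that add atoms: acetylene (used as LiC≡CH), C#C
Why: SN2 displacement of the primary triflate by lithium acetylide at low temperature leaves the trisubstituted epoxide and both stereocentres untouched and installs a latent aldehyde that cannot attack the epoxide in step 9.

Step 5
Reactants: 7 propargyl alcohol (prop-2-yn-1-ol)
Product: 9 (2Z)-3-iodo-2-methylprop-2-en-1-ol, via alkenylmagnesium alkoxide 8 (not isolated)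
Conditions: MeMgBr (2.5 equiv), CuI (10 mol %), THF, −10 → 23 °C; then I2, −78 → 0 °C
Reagents that add atoms: methylmagnesium bromide, C[Mg]Br; iodine, [I][I]
Why: CuI-catalysed anti-carbomagnesiation of the propargylic alkoxide puts methyl on C2 and magnesium cis to the CH2O group, and iodinolysis with retention gives only the Z iodoalkene.

Step 6
Reactants: 9 (2Z)-3-iodo-2-methylprop-2-en-1-ol
Product: 10 (2Z)-3-iodo-2-methylprop-2-en-1-yl acetate
Conditions: Ac2O, pyridine, DMAP (cat.), CH2Cl2, 0 °C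
Reagents that add atoms: acetic anhydride, CC(=O)OC(C)=O
Why: Routine acetylation installs the acetate of the target early and keeps the alcohol from being oxidised on palladium in the next step.

Step 7
Reactants: 10 (2Z)-3-iodo-2-methylprop-2-en-1-yl acetate; 11 methyl 1-hydroxycyclopropane-1-carboxylate
Product: 13 methyl (5Z)-7-acetoxy-6-methyl-2-oxohept-5-enoate, via palladium homoenolate 12 (not isolated)
Conditions: Pd(OAc)2 (5 mol %), XPhos (10 mol %), Cs2CO3, toluene, 50 °C
Reagents that add atoms: none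
Why: In this palladium-catalysed ring-opening cross-coupling of a cyclopropanol, β-carbon elimination of the palladium cyclopropoxide gives a ketone homoenolate (the β-carbon of the 2-oxo ester as nucleophile) that couples with the alkenyl iodide with retention of the Z geometry, the bulky phosphine favouring reductive elimination over β-hydride loss.

Step 8
Reactants: 13 methyl (5Z)-7-acetoxy-6-methyl-2-oxohept-5-enoate
Product: 14 (5Z)-7-acetoxy-6-methyl-2-oxohept-5-enoic acid
Conditions: LiOH (1.05 equiv), THF–H2O, 0 °C, 15 min; then 1 M HCl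
Reagents that add atoms: lithium hydroxide, [Li+].[OH-]
Why: The 2-oxo ester is far more electrophilic than the primary allylic acetate, so one equivalent of hydroxide at 0 °C saponifies it selectively.

Step 9
Reactants: 6 alkynyl epoxide; 14 (5Z)-7-acetoxy-6-methyl-2-oxohept-5-enoic acid
Product: 16 hemiketal lactone (5S,6R)-3-[(3Z)-5-acetoxy-4-methylpent-3-en-1-yl]-5-{(3Z)-5-[(tert-butyldiphenylsilyl)oxy]-3-methylpent-3-en-1-yl}-3-hydroxy-6-methyl-6-(prop-2-yn-1-yl)-1,4-dioxan-2-one (both C3 epimers), via open hydroxy keto ester 15 (not isolated)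
Conditions: 14 (2 equiv), 4 Å molecular sieves, CH2Cl2 (1 M), 0 → 23 °C
Reagents that add atoms: none
Why: The strong 2-oxo acid (pKa about 2.5) protonates the epoxide and its carboxylate opens it at the tertiary carbon with inversion (acid-mediated epoxide acidolysis, borderline SN2), setting 6R while 5S is retained, and the freed secondary hydroxyl then adds to the activated ketone to close the six-membered hemiketal lactone.

Step 10
Reactants: 16 hemiketal lactone
Product: 17 hemiketal acetate (5S,6R)-3-acetoxy-3-[(3Z)-5-acetoxy-4-methylpent-3-en-1-yl]-5-{(3Z)-5-[(tert-butyldiphenylsilyl)oxy]-3-methylpent-3-en-1-yl}-6-methyl-6-(prop-2-yn-1-yl)-1,4-dioxan-2-one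
Conditions: Ac2O, DMAP (0.2 equiv), pyridine, CH2Cl2, 23 °C
Reagents that add atoms: acetic anhydride, CC(=O)OC(C)=O
Why: Acetylation of the acidic hemiketal hydroxyl (as in peracetylation of 2-ulosonic esters; the ring-chain equilibrium lies on the cyclic side) turns C3 into an acceptor carbon with a reducible leaving group.

Step 11
Reactants: 17 hemiketal acetate
Product: 19 aldehyde (5S,6R)-3-acetoxy-3-[(3Z)-5-acetoxy-4-methylpent-3-en-1-yl]-5-{(3Z)-5-[(tert-butyldiphenylsilyl)oxy]-3-methylpent-3-en-1-yl}-6-methyl-6-(3-oxopropyl)-1,4-dioxan-2-one, via alkenylborane 18 (not isolated)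
Conditions: Cy2BH (1.3 equiv), THF, 0 °C; then 30% H2O2, pH 7 phosphate buffer, 0 → 23 °C
Reagents that add atoms: hydrogen peroxide, OO
Why: Brown hydroboration of the terminal alkyne with a hindered dialkylborane is anti-Markovnikov and much faster than attack on the trisubstituted alkenes or esters, and buffered oxidation of the alkenylborane gives the aldehyde.

Step 12
Reactants: 19 aldehyde
Product: 21 bicyclic silyl ether [(2Z)-5-[(1R,2S,5R,9S)-9-{(3Z)-5-[(tert-butyldiphenylsilyl)oxy]-3-methylpent-3-en-1-yl}-2-hydroxy-5-methyl-7-oxo-6,8-dioxabicyclo[3.2.2]nonan-1-yl]-2-methylpent-2-en-1-yl] acetate, via samarium enolate 20 (not isolated)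
Conditions: SmI2 (2.5 equiv), THF, −78 → 0 °C, slow addition of 19 at high dilution
Reagents that add atoms: none
Why: Two electrons from SmI2 expel the acetate and turn the acceptor ketal carbon C3 into an α-oxy carbanion (held as the trivalent samarium enolate), which adds to the tethered aldehyde in a samarium Reformatsky-type reductive aldol known for anomeric acetates of 2-ulosonic esters; the bridge can only form on the face carrying the tether (C1 = R), and samarium chelation between enolate oxygen and aldehyde oxygen puts the new hydroxyl syn to the lactone carbonyl (C2 = S).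

Step 13
Reactants: 21 bicyclic silyl ether
Product: 22 CNP0174851.1 [(2Z)-5-[(1R,2S,5R,9S)-2-hydroxy-9-[(3Z)-5-hydroxy-3-methylpent-3-en-1-yl]-5-methyl-7-oxo-6,8-dioxabicyclo[3.2.2]nonan-1-yl]-2-methylpent-2-en-1-yl] acetate
Conditions: HF·pyridine, pyridine, THF, 0 → 23 °C
Reagents that add atoms: none
Why: Buffered fluoride desilylation frees the primary allylic alcohol and spares the allylic acetate and the β-hydroxy lactone.

**Compound list**

1 | nerol, (2Z)-3,7-dimethylocta-2,6-dien-1-ol | CC(C)=CCC/C(C)=C\CO | starting material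
2 | tert-butyl{[(2Z)-3,7-dimethylocta-2,6-dien-1-yl]oxy}diphenylsilane | CC(C)=CCC/C(C)=C\CO[Si](c1ccccc1)(c1ccccc1)C(C)(C)C | intermediate
3 | (2E,6Z)-8-[(tert-butyldiphenylsilyl)oxy]-2,6-dimethylocta-2,6-dien-1-ol | OC/C(C)=C/CC/C(C)=C\CO[Si](c1ccccc1)(c1ccccc1)C(C)(C)C | intermediate
4 | [(2S,3S)-3-{(3Z)-5-[(tert-butyldiphenylsilyl)oxy]-3-methylpent-3-en-1-yl}-2-methyloxiran-2-yl]methanol | OC[C@]1(C)O[C@H]1CC/C(C)=C\CO[Si](c1ccccc1)(c1ccccc1)C(C)(C)C | intermediate
5 | [(2S,3S)-3-{(3Z)-5-[(tert-butyldiphenylsilyl)oxy]-3-methylpent-3-en-1-yl}-2-methyloxiran-2-yl]methyl trifluoromethanesulfonate | O=S(=O)(OC[C@]1(C)O[C@H]1CC/C(C)=C\CO[Si](c1ccccc1)(c1ccccc1)C(C)(C)C)C(F)(F)F | intermediate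
6 | tert-butyl({(2Z)-3-methyl-5-[(2S,3S)-3-methyl-3-(prop-2-yn-1-yl)oxiran-2-yl]pent-2-en-1-yl}oxy)diphenylsilane | C#CC[C@]1(C)O[C@H]1CC/C(C)=C\CO[Si](c1ccccc1)(c1ccccc1)C(C)(C)C | intermediate
7 | propargyl alcohol, prop-2-yn-1-ol | C#CCO | starting material
8 | bromomagnesium (2Z)-3-(bromomagnesio)-2-methylprop-2-en-1-olate | Br[Mg]OC/C(C)=C\[Mg]Br | intermediate
9 | (2Z)-3-iodo-2-methylprop-2-en-1-ol | OC/C(C)=C\I | intermediate
10 | (2Z)-3-iodo-2-methylprop-2-en-1-yl acetate | CC(=O)OC/C(C)=C\I | intermediate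
11 | methyl 1-hydroxycyclopropane-1-carboxylate | COC(=O)C1(O)CC1 | starting material
12 | [(1Z)-3-acetoxy-2-methylprop-1-en-1-yl](4-methoxy-3,4-dioxobutyl)palladium, phosphine ligand omitted | COC(=O)C(=O)CC[Pd]/C=C(C)\COC(C)=O | intermediate
13 | methyl (5Z)-7-acetoxy-6-methyl-2-oxohept-5-enoate | COC(=O)C(=O)CC/C=C(C)\COC(C)=O | intermediate
14 | (5Z)-7-acetoxy-6-methyl-2-oxohept-5-enoic acid | CC(=O)OC/C(C)=C\CCC(=O)C(=O)O | intermediate
15 | (2Z,6S,7R)-1-[(tert-butyldiphenylsilyl)oxy]-6-hydroxy-3,7-dimethyldec-2-en-9-yn-7-yl (5Z)-7-acetoxy-6-methyl-2-oxohept-5-enoate | O=C(O[C@](C)(CC#C)[C@@H](O)CC/C(C)=C\CO[Si](c1ccccc1)(c1ccccc1)C(C)(C)C)C(=O)CC/C=C(C)\COC(C)=O | intermediate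
16 | (5S,6R)-3-[(3Z)-5-acetoxy-4-methylpent-3-en-1-yl]-5-{(3Z)-5-[(tert-butyldiphenylsilyl)oxy]-3-methylpent-3-en-1-yl}-3-hydroxy-6-methyl-6-(prop-2-yn-1-yl)-1,4-dioxan-2-one, both C3 epimers | O=C1O[C@](C)(CC#C)[C@H](CC/C(C)=C\CO[Si](c2ccccc2)(c2ccccc2)C(C)(C)C)OC1(O)CC/C=C(C)\COC(C)=O | intermediate
17 | (5S,6R)-3-acetoxy-3-[(3Z)-5-acetoxy-4-methylpent-3-en-1-yl]-5-{(3Z)-5-[(tert-butyldiphenylsilyl)oxy]-3-methylpent-3-en-1-yl}-6-methyl-6-(prop-2-yn-1-yl)-1,4-dioxan-2-one, both C3 epimers | O=C1O[C@](C)(CC#C)[C@H](CC/C(C)=C\CO[Si](c2ccccc2)(c2ccccc2)C(C)(C)C)OC1(OC(C)=O)CC/C=C(C)\COC(C)=O | intermediate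
18 | 17 with the 6-(prop-2-yn-1-yl) group converted into 6-[(2E)-3-(dicyclohexylboranyl)prop-2-en-1-yl] | O=C1O[C@](C)(C/C=C/B(C2CCCCC2)C2CCCCC2)[C@H](CC/C(C)=C\CO[Si](c2ccccc2)(c2ccccc2)C(C)(C)C)OC1(OC(C)=O)CC/C=C(C)\COC(C)=O | intermediate
19 | (5S,6R)-3-acetoxy-3-[(3Z)-5-acetoxy-4-methylpent-3-en-1-yl]-5-{(3Z)-5-[(tert-butyldiphenylsilyl)oxy]-3-methylpent-3-en-1-yl}-6-methyl-6-(3-oxopropyl)-1,4-dioxan-2-one, both C3 epimers | O=C1O[C@](C)(CCC=O)[C@H](CC/C(C)=C\CO[Si](c2ccccc2)(c2ccccc2)C(C)(C)C)OC1(OC(C)=O)CC/C=C(C)\COC(C)=O | intermediate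
20 | trivalent samarium enolate: (5S,6R)-3-[(3Z)-5-acetoxy-4-methylpent-3-en-1-yl]-5-{(3Z)-5-[(tert-butyldiphenylsilyl)oxy]-3-methylpent-3-en-1-yl}-2-[(diiodosamarium)oxy]-6-methyl-6-(3-oxopropyl)-5,6-dihydro-1,4-dioxine | I[Sm](I)OC1=C(CC/C=C(C)\COC(C)=O)O[C@@H](CC/C(C)=C\CO[Si](c2ccccc2)(c2ccccc2)C(C)(C)C)[C@@](C)(CCC=O)O1 | intermediate
21 | [(2Z)-5-[(1R,2S,5R,9S)-9-{(3Z)-5-[(tert-butyldiphenylsilyl)oxy]-3-methylpent-3-en-1-yl}-2-hydroxy-5-methyl-7-oxo-6,8-dioxabicyclo[3.2.2]nonan-1-yl]-2-methylpent-2-en-1-yl] acetate | CC(=O)OC/C(C)=C\CC[C@@]12O[C@@H](CC/C(C)=C\CO[Si](c3ccccc3)(c3ccccc3)C(C)(C)C)[C@@](C)(CC[C@@H]1O)OC2=O | intermediate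
22 | CNP0174851.1, [(2Z)-5-[(1R,2S,5R,9S)-2-hydroxy-9-[(3Z)-5-hydroxy-3-methylpent-3-en-1-yl]-5-methyl-7-oxo-6,8-dioxabicyclo[3.2.2]nonan-1-yl]-2-methylpent-2-en-1-yl] acetate | CC(=O)OC/C(C)=C\CC[C@@]12O[C@@H](CC/C(C)=C\CO)[C@@](C)(CC[C@@H]1O)OC2=O | target

**Step count and weak points**

Total steps: 13 (fragment 1: steps 1–4; fragment 2: steps 5–8; union and endgame: steps 9–13). Longest linear sequence: 9 steps (1–4, then 9–13).

Step 12 (ring closure). Risks are pinacol coupling or reduction of the aldehyde, protonation of the enolate (plain loss of the acetoxy group) and the wrong C2 epimer. The fallback sets out from 19 and comes back at 21, replacing the aldol by an acylation followed by a stereoselective reduction. Pinnick oxidation (NaClO2, NaH2PO4, 2-methylbut-2-ene) gives the carboxylic acid F1, and TMSCHN2 gives the methyl ester F2. SmI2 then generates the same enolate with no reducible aldehyde present, and intramolecular Claisen acylation gives the bicyclic 2-ketone F3. Zn(BH4)2 reduces F3 from the face opposite the zinc chelate that spans the ketone and lactone carbonyl oxygens, giving 21.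

Step 9 (epoxide acidolysis and hemiketalisation). Risks are attack at the secondary carbon, elimination or 1,2-shift at the tertiary centre, and cation–alkene cyclisation onto the neryl alkene. The fallback sets out from 6 (and uses 14) and comes back at 16, acylating a preformed tertiary alcohol instead of substituting at the tertiary carbon. HClO4 (cat.) in THF–H2O opens the epoxide with water at the tertiary carbon with inversion to give the anti-diol F4. TESCl and imidazole silylate only the secondary hydroxyl to give the triethylsilyl ether F5. Acid 14 is converted with Cl2CHOMe into the acid chloride F6, which acylates the tertiary alcohol of F5 (pyridine, DMAP) to give the keto ester F7. HF·pyridine at 0 °C removes only the triethylsilyl group, and the freed hydroxyl closes onto the ketone to give 16.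

Step 7 (homoenolate cross-coupling). Risks are β-hydride elimination from the palladium homoenolate, ionisation of the allylic acetate by zerovalent palladium, and base-induced self-condensation of the 2-oxo ester. The fallback sets out from 9 and comes back at 13, using a Heck reaction in place of the homoenolate. Iodo alcohol 9 and methyl 2-hydroxybut-3-enoate under Jeffery conditions (Pd(OAc)2, Bu4NCl, NaHCO3, DMF, 23 °C) undergo carbopalladation followed by β-hydride elimination toward the carbinol; the enol tautomerises to the hydroxy keto ester F8. Acetylation (Ac2O, pyridine) then gives 13.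

Further compounds

F1 | step 12 | carboxylic acid: 19 with the 3-oxopropyl group oxidised to 2-carboxyethyl | O=C1O[C@](C)(CCC(=O)O)[C@H](CC/C(C)=C\CO[Si](c2ccccc2)(c2ccccc2)C(C)(C)C)OC1(OC(C)=O)CC/C=C(C)\COC(C)=O
F2 | step 12 | methyl ester of F1 | O=C1O[C@](C)(CCC(=O)OC)[C@H](CC/C(C)=C\CO[Si](c2ccccc2)(c2ccccc2)C(C)(C)C)OC1(OC(C)=O)CC/C=C(C)\COC(C)=O
F3 | step 12 | bicyclic 2-ketone: [(2Z)-5-[(1R,5R,9S)-9-{(3Z)-5-[(tert-butyldiphenylsilyl)oxy]-3-methylpent-3-en-1-yl}-5-methyl-2,7-dioxo-6,8-dioxabicyclo[3.2.2]nonan-1-yl]-2-methylpent-2-en-1-yl] acetate | CC(=O)OC/C(C)=C\CC[C@@]12O[C@@H](CC/C(C)=C\CO[Si](c3ccccc3)(c3ccccc3)C(C)(C)C)[C@@](C)(CCC1=O)OC2=O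
F4 | step 9 | anti-diol: (2Z,6S,7R)-1-[(tert-butyldiphenylsilyl)oxy]-3,7-dimethyldec-2-en-9-yne-6,7-diol | O[C@](C)(CC#C)[C@@H](O)CC/C(C)=C\CO[Si](c1ccccc1)(c1ccccc1)C(C)(C)C
F5 | step 9 | triethylsilyl ether: (2Z,6S,7R)-1-[(tert-butyldiphenylsilyl)oxy]-3,7-dimethyl-6-[(triethylsilyl)oxy]dec-2-en-9-yn-7-ol | O[C@](C)(CC#C)[C@@H](O[Si](CC)(CC)CC)CC/C(C)=C\CO[Si](c1ccccc1)(c1ccccc1)C(C)(C)C
F6 | step 9 | acid chloride: (5Z)-7-acetoxy-6-methyl-2-oxohept-5-enoyl chloride | CC(=O)OC/C(C)=C\CCC(=O)C(Cl)=O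
F7 | step 9 | keto ester: (2Z,6S,7R)-1-[(tert-butyldiphenylsilyl)oxy]-3,7-dimethyl-6-[(triethylsilyl)oxy]dec-2-en-9-yn-7-yl (5Z)-7-acetoxy-6-methyl-2-oxohept-5-enoate | O=C(O[C@](C)(CC#C)[C@@H](O[Si](CC)(CC)CC)CC/C(C)=C\CO[Si](c1ccccc1)(c1ccccc1)C(C)(C)C)C(=O)CC/C=C(C)\COC(C)=O
F8 | step 7 | hydroxy keto ester: methyl (5Z)-7-hydroxy-6-methyl-2-oxohept-5-enoate | COC(=O)C(=O)CC/C=C(C)\CO
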